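At early times the grey run's substrate barely moves, still 99.6% at 5.00 h, so [substrate] stays near its charge. If the rate goes as [substrate][target], it is pseudo-first-order in [target], and the ratio [target]/[substrate] grows exponentially at a pace proportional to the charge.

| flask | substrate | temperature | remark | time |
|---|---|---|---|---|
| green | 0.080 M | 20 °C | run made earlier |  |
| grey | 0.32 M | 38 °C | run made earlier |  |
| south | 0.16 M | 50 °C |  | 10 h |
| north | 0.16 M | 25 °C |  | 10 h |
| north-west | 0.16 M |  | at 50 °C until 5.0 h, from then on at 25 °C | 10 h |

- green (time / h: target / %, substrate / %): 4.00: 0.6, 99.9; 6.00: 0, 99.5; 12.0: 0, 99.9; 20.0: 0, 100.5; 25.0: 0, 99.4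
- grey (time / h: target / %, substrate / %): 1.50: 0, 100.1; 2.50: 0, 99.6; 5.00: 0.6, 99.6; 8.00: 4.7, 95.8; 10.0: 12.7, 86.6

(each reading ± 0.5 percentage points)

- the flask that comes out highest in amount of target, in percent of the substrate charged, or "all alike" when all lie within 1.5 percentage points (south / north / north-west / all alike)
- target at the end, in percent of the substrate charged, south
- target at the end, in percent of the substrate charged, north
- target at the end, in percent of the substrate charged, north-west

I read the grey run between 8.00 h and 10.0 h. The doubling time of that ratio, multiplied by the charge of substrate, should depend on temperature but not on the charge. I call this the doubling product, and the readings give 0.405 M·h at 38 °C, with their scatter in it.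

North looks nearly like the green run, and the product compares them. At 38 °C, green would double every 5.06 h and north every 2.53 h. Yet at that pace north's 10 h hold 3.95 doublings, fewer than the 4.94 in green's 25.0 h. Green's target read 0% at that time, against a scatter of 0.5 percentage points. North is warmer, at 25 °C against 20 °C, but I still expected a trace there.

South and north-west are the same flask up to 5.0 h, and after that north-west runs on the slower pace of 25 °C. So I put south first, north-west second and north last.

The forecast named south, with 50% for south, 0.1% for north and 4% for north-west. Its ground was: “This looks autocatalytic: a slow direct route seeds the target, then growth is exponential”.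

The flasks gave 97.5% in south, 0.0155% in north and 16.9% in north-west, so south came out highest.

    substrate + target → 2 target (k = 0.00200 /M/s, Ea = 81.0 kJ/mol)
    substrate → target (k = 1.30 × 10⁻⁷ /s, Ea = 125 kJ/mol)
    substrate → decomposition product (k = 4.30 × 10⁻⁸ /s, Ea = 118 kJ/mol)
    (constants at 50 °C)

After the change, north-west's ratio doubled every 7.52 h. That makes a doubling product of 1.20 M·h at 25 °C, 2.96 times the 0.405 M·h of the grey run. The neighbour of north, charged with a quarter as much substrate (0.040 M), then has a doubling time of 30.0 h. Its 10 h hold 0.333 of a doubling, against 1.33 in north. Its target ended at 0.0106%, against 0.0155% in north.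

Readings and results are calculated for an exercise, and the scatter is random.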